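## Retrosynthetic overview

1. Target ⇒ its 7,8-acetonide ⇒ (2R)-2-chloro lactone + (2E,4E)-muconic acid. The C2–O bond is made last by an invertive carboxylate SN2, so the dienoate never meets the metathesis catalyst.
2. Ten-membered lactone ⇒ ring-closing metathesis at C5=C6 of the ester formed from the C6–C9/propyl alcohol fragment (C9–OH) and (2R)-2-chlorohex-5-enoic acid.
3. Alcohol fragment ⇒ chelation-controlled reduction (C9) of the acetonide of a syn-α,β-dihydroxy ketone ⇒ amino-acid-catalysed syn-aldol of 1-hydroxypentan-2-one with (E)-but-2-enal (C7–C8 bond; C7 and C8 are the first stereocenters).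
4. Acid fragment ⇒ amine-catalysed α-chlorination and oxidation of hex-5-enal (C2).
5. Ring order: the temporary dioxolane first (step 2), then the ten-membered lactone (step 6), the only ring of the target.

Assumption: the SMILES is read as (2S,7R,8S,9R) with a 5E ring alkene and a (2E,4E)-muconic half ester, and 1-hydroxypentan-2-one, (2E)-but-2-enal, hex-5-enal and (2E,4E)-hexa-2,4-dienedioic acid are taken as catalogue chemicals.

## Route

Step 1
Reactants: 1 1-hydroxypentan-2-one; 2 (2E)-but-2-enal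
Product: 3 (5S,6R,7E)-5,6-dihydroxynon-7-en-4-one
Conditions: O-tert-butyl-D-threonine (20 mol %), 1 (3 equiv), N-methylpyrrolidone with 3 vol % H2O, 4 °C, 2 added by syringe pump over 12 h, 48 h
Reagents that add atoms: none
Why: Proposed new method: a primary-amino-acid enamine-catalysed direct syn-aldol between an unprotected 1-hydroxyalkan-2-one and an enolisable enal, the closest known reaction being the O-tert-butylthreonine-catalysed syn-aldol of hydroxyacetone or dihydroxyacetone with aromatic and saturated aldehydes; the amine condenses with the ketone to the (Z)-enamine on the hydroxylated carbon (internal N–H···O hydrogen bond), the catalyst CO2H hydrogen-bonds the aldehyde oxygen so that attack is 1,2 and not conjugate, and the D-catalyst delivers the enamine to the Si face of 2 through a chair-like transition state, which sets C5 (S) and C6 (R) syn.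

Step 2
Reactants: 3 (5S,6R,7E)-5,6-dihydroxynon-7-en-4-one
Product: 4 1-[(4S,5R)-2,2-dimethyl-5-[(1E)-prop-1-en-1-yl]-1,3-dioxolan-4-yl]butan-1-one
Conditions: 2,2-dimethoxypropane (3 equiv), pyridinium p-toluenesulfonate (5 mol %), CH2Cl2, rt
Reagents that add atoms: 2,2-dimethoxypropane, COC(C)(C)OC
Why: acid-catalysed transketalisation (acetonide formation) of the syn-diol gives the more stable trans-4,5-disubstituted dioxolane without touching either stereocenter.

Step 3
Reactants: 4 1-[(4S,5R)-2,2-dimethyl-5-[(1E)-prop-1-en-1-yl]-1,3-dioxolan-4-yl]butan-1-one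
Product: 5 (1R)-1-[(4R,5R)-2,2-dimethyl-5-[(1E)-prop-1-en-1-yl]-1,3-dioxolan-4-yl]butan-1-ol
Conditions: Zn(BH4)2 (0.2 M in Et2O, 1.5 equiv), Et2O, −30 to 0 °C; aq. NH4Cl work-up
Reagents that add atoms: none
Why: chelation-controlled (Cram-chelate) reduction, in which zinc bridges the carbonyl and the α-dioxolane oxygen and hydride enters from the face of the α-hydrogen, gives the 1,2-anti carbinol (R).

Step 4
Reactants: 6 hex-5-enal
Product: 8 (2R)-2-chlorohex-5-enoic acid, via (2R)-2-chlorohex-5-enal 7 (not isolated)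
Conditions: (2S,5S)-2,5-diphenylpyrrolidine (10 mol %), N-chlorosuccinimide (1.3 equiv), CH2Cl2, 0 °C to rt; then t-BuOH/H2O, 2-methylbut-2-ene (10 equiv), NaH2PO4, NaClO2, 0 °C
Reagents that add atoms: N-chlorosuccinimide, O=C1CCC(=O)N1Cl; sodium chlorite NaClO2, [Na+].[O-]Cl=O
Why: enamine-catalysed asymmetric α-chlorination (Jørgensen type) sets C2, the phenyl group next to the enamine shielding one face so that chlorine enters to give the (R)-aldehyde, and Pinnick oxidation in the same flask turns the configurationally labile aldehyde into the stable acid.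

Step 5
Reactants: 5 (1R)-1-[(4R,5R)-2,2-dimethyl-5-[(1E)-prop-1-en-1-yl]-1,3-dioxolan-4-yl]butan-1-ol; 8 (2R)-2-chlorohex-5-enoic acid
Product: 9 (1R)-1-[(4R,5R)-2,2-dimethyl-5-[(1E)-prop-1-en-1-yl]-1,3-dioxolan-4-yl]butyl (2R)-2-chlorohex-5-enoate
Conditions: N,N'-dicyclohexylcarbodiimide (1.3 equiv), 4-(dimethylamino)pyridine (5 mol %), CH2Cl2, −20 to 0 °C
Reagents that add atoms: none
Why: Steglich esterification joins the two fragments with retention at the carbinol carbon, and low temperature with little 4-(dimethylamino)pyridine keeps the α-chloro acyl group from epimerising.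

Step 6
Reactants: 9 (1R)-1-[(4R,5R)-2,2-dimethyl-5-[(1E)-prop-1-en-1-yl]-1,3-dioxolan-4-yl]butyl (2R)-2-chlorohex-5-enoate
Product: 10 (3R,6E,8R,9R,10R)-3-chloro-8,9-(isopropylidenedioxy)-10-propyl-3,4,5,8,9,10-hexahydro-2H-oxecin-2-one
Conditions: second-generation Grubbs catalyst RuCl2(=CHPh)(PCy3)(H2IMes) (10 mol %), CH2Cl2 (2 mM), 40 °C
Reagents that add atoms: none
Why: ring-closing metathesis between the terminal alkene and the propenyl group (loss of propene) closes the ten-membered lactone, and the E alkene is expected because the trans-fused dioxolane holds C6–C7–C8–C9 extended.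

Step 7
Reactants: 10 (3R,6E,8R,9R,10R)-3-chloro-8,9-(isopropylidenedioxy)-10-propyl-3,4,5,8,9,10-hexahydro-2H-oxecin-2-one; 11 (2E,4E)-hexa-2,4-dienedioic acid
Product: 12 (2E,4E)-6-{[(3S,6E,8R,9R,10R)-8,9-(isopropylidenedioxy)-2-oxo-10-propyl-3,4,5,8,9,10-hexahydro-2H-oxecin-3-yl]oxy}-6-oxohexa-2,4-dienoic acid
Conditions: 11 (6 equiv), Cs2CO3 (3 equiv), DMF, 4 Å molecular sieves, 50 °C, 24 h; dilute citric acid work-up
Reagents that add atoms: none
Why: SN2 displacement of the carbonyl-activated α-chloride by cesium hydrogen muconate (cesium carboxylate alkylation) goes with Walden inversion to the (S)-acyloxy centre, and the excess of the symmetrical diacid holds the reaction at the half ester.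

Step 8
Reactants: 12 (2E,4E)-6-{[(3S,6E,8R,9R,10R)-8,9-(isopropylidenedioxy)-2-oxo-10-propyl-3,4,5,8,9,10-hexahydro-2H-oxecin-3-yl]oxy}-6-oxohexa-2,4-dienoic acid
Product: 13 (2E,4E)-6-{[(3S,6E,8R,9S,10R)-8,9-dihydroxy-2-oxo-10-propyl-3,4,5,8,9,10-hexahydro-2H-oxecin-3-yl]oxy}-6-oxohexa-2,4-dienoic acid
Conditions: CF3CO2H/H2O (9:1), CH2Cl2, 0 °C to rt
Reagents that add atoms: none
Why: acid-catalysed acetal hydrolysis frees the 7,8-diol and leaves the lactone, the half ester and all four stereocenters untouched.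

## Compound list

1 | 1-hydroxypentan-2-one | CCCC(=O)CO | starting material
2 | (2E)-but-2-enal | C/C=C/C=O | starting material
3 | (5S,6R,7E)-5,6-dihydroxynon-7-en-4-one | CCCC(=O)[C@@H](O)[C@H](O)/C=C/C | intermediate
4 | 1-[(4S,5R)-2,2-dimethyl-5-[(1E)-prop-1-en-1-yl]-1,3-dioxolan-4-yl]butan-1-one | CCCC(=O)[C@H]1OC(C)(C)O[C@@H]1/C=C/C | intermediate
5 | (1R)-1-[(4R,5R)-2,2-dimethyl-5-[(1E)-prop-1-en-1-yl]-1,3-dioxolan-4-yl]butan-1-ol | CCC[C@@H](O)[C@H]1OC(C)(C)O[C@@H]1/C=C/C | intermediate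
6 | hex-5-enal | C=CCCCC=O | starting material
7 | (2R)-2-chlorohex-5-enal | O=C[C@H](Cl)CCC=C | intermediate
8 | (2R)-2-chlorohex-5-enoic acid | OC(=O)[C@H](Cl)CCC=C | intermediate
9 | (1R)-1-[(4R,5R)-2,2-dimethyl-5-[(1E)-prop-1-en-1-yl]-1,3-dioxolan-4-yl]butyl (2R)-2-chlorohex-5-enoate | CCC[C@@H](OC(=O)[C@H](Cl)CCC=C)[C@H]1OC(C)(C)O[C@@H]1/C=C/C | intermediate
10 | (3R,6E,8R,9R,10R)-3-chloro-8,9-(isopropylidenedioxy)-10-propyl-3,4,5,8,9,10-hexahydro-2H-oxecin-2-one (ten-membered lactone: O1, C2=O, Cl on C3, E-alkene C6=C7, acetonide on O8/O9, propyl on C10) | CCC[C@H]1OC(=O)[C@H](Cl)CC/C=C/[C@H]2OC(C)(C)O[C@H]12 | intermediate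
11 | (2E,4E)-hexa-2,4-dienedioic acid (trans,trans-muconic acid) | OC(=O)/C=C/C=C/C(=O)O | starting material
12 | (2E,4E)-6-{[(3S,6E,8R,9R,10R)-8,9-(isopropylidenedioxy)-2-oxo-10-propyl-3,4,5,8,9,10-hexahydro-2H-oxecin-3-yl]oxy}-6-oxohexa-2,4-dienoic acid | CCC[C@H]1OC(=O)[C@@H](OC(=O)/C=C/C=C/C(=O)O)CC/C=C/[C@H]2OC(C)(C)O[C@H]12 | intermediate
13 | (2E,4E)-6-{[(3S,6E,8R,9S,10R)-8,9-dihydroxy-2-oxo-10-propyl-3,4,5,8,9,10-hexahydro-2H-oxecin-3-yl]oxy}-6-oxohexa-2,4-dienoic acid | CCC[C@H]1OC(=O)[C@@H](OC(=O)/C=C/C=C/C(=O)O)CC/C=C/[C@@H](O)[C@@H]1O | target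

## Step count and risks

Total: 8 steps. Longest linear sequence: 7 steps (steps 1, 2, 3, 5, 6, 7, 8 from compound 1); step 4 is a one-step branch.

The three steps most likely to fail:

**Step 1 (the proposed new aldol).** The enal may self-condense through its dienamine, the enamine may add 1,4, and the diastereo- and enantioselectivity on this donor/acceptor pair are untested. The fallback uses known chemistry, sets out from 2 and comes back at 4. A Lewis-base-catalysed glycolate aldol is run on 2 with the trimethylsilyl ketene acetal of methyl [(tert-butyldimethylsilyl)oxy]acetate (SiCl4, 3 mol % of (S,S)-N,N'-bis(3,5-dimethyl-4-oxido-4,5-dihydro-3H-dinaphtho[2,1-d:1',2'-f][1,3,2]diazaphosphepin-4-yl)-N,N'-dimethylpentane-1,5-diamine, CH2Cl2, −78 °C). This catalyst enantiomer is chosen for Si-face attack, and the reaction type is documented to give syn adducts with conjugated aldehydes. It gives methyl (2S,3R,4E)-2-[(tert-butyldimethylsilyl)oxy]-3-hydroxyhex-4-enoate F1. Bu4NF/AcOH then gives methyl (2S,3R,4E)-2,3-dihydroxyhex-4-enoate F2. 2,2-Dimethoxypropane with pyridinium p-toluenesulfonate gives methyl (4S,5R)-2,2-dimethyl-5-[(1E)-prop-1-en-1-yl]-1,3-dioxolane-4-carboxylate F3. MeNHOMe·HCl with i-PrMgCl gives (4S,5R)-N-methoxy-N,2,2-trimethyl-5-[(1E)-prop-1-en-1-yl]-1,3-dioxolane-4-carboxamide F4, and n-PrMgBr converts this Weinreb amide into ketone 4.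

**Step 6 (ring-closing metathesis).** It may give the Z lactone or oligomers. The fallback sets out from 5 and 8 and comes back at 10; it builds the alkene in the open chain and closes the ring at the C9–O bond instead. Cross-metathesis of 5 with 8 (3 equiv; second-generation Hoveyda–Grubbs catalyst RuCl2(=CH-C6H4-2-O-i-Pr)(H2IMes), CH2Cl2, 40 °C) gives (2R,5E)-2-chloro-6-[(4R,5R)-5-[(1R)-1-hydroxybutyl]-2,2-dimethyl-1,3-dioxolan-4-yl]hex-5-enoic acid F5. Shiina macrolactonisation (2-methyl-6-nitrobenzoic anhydride, 4-(dimethylamino)pyridine, CH2Cl2, slow addition, rt) then gives 10. Activating the α-chloro acid this way carries some risk of epimerisation at C2.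

**Step 7 (SN2 on the ring).** Backside approach to C2 may be blocked by the ten-membered ring, giving elimination or no reaction. The fallback sets out from 9 and comes back at 12; the C2–O bond is made on the open chain with a small carboxylate and the muconate is then attached by O-acylation. CsO2CH (5 equiv, DMF, 50 °C) displaces the chloride with inversion to give (1R)-1-[(4R,5R)-2,2-dimethyl-5-[(1E)-prop-1-en-1-yl]-1,3-dioxolan-4-yl]butyl (2S)-2-(formyloxy)hex-5-enoate F6. KHCO3/MeOH removes the formyl group to give (1R)-1-[(4R,5R)-2,2-dimethyl-5-[(1E)-prop-1-en-1-yl]-1,3-dioxolan-4-yl]butyl (2S)-2-hydroxyhex-5-enoate F7. Ring-closing metathesis as in step 6 gives (3S,6E,8R,9R,10R)-3-hydroxy-8,9-(isopropylidenedioxy)-10-propyl-3,4,5,8,9,10-hexahydro-2H-oxecin-2-one F8. Steglich acylation of its free hydroxyl with 11 (6 equiv; N-ethyl-N'-(3-dimethylaminopropyl)carbodiimide hydrochloride, 4-(dimethylamino)pyridine, DMF) gives 12.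

## Further compounds

F1 | step 1 | methyl (2S,3R,4E)-2-[(tert-butyldimethylsilyl)oxy]-3-hydroxyhex-4-enoate | COC(=O)[C@@H](O[Si](C)(C)C(C)(C)C)[C@H](O)/C=C/C
F2 | step 1 | methyl (2S,3R,4E)-2,3-dihydroxyhex-4-enoate | COC(=O)[C@@H](O)[C@H](O)/C=C/C
F3 | step 1 | methyl (4S,5R)-2,2-dimethyl-5-[(1E)-prop-1-en-1-yl]-1,3-dioxolane-4-carboxylate | COC(=O)[C@H]1OC(C)(C)O[C@@H]1/C=C/C
F4 | step 1 | (4S,5R)-N-methoxy-N,2,2-trimethyl-5-[(1E)-prop-1-en-1-yl]-1,3-dioxolane-4-carboxamide | CON(C)C(=O)[C@H]1OC(C)(C)O[C@@H]1/C=C/C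
F5 | step 6 | (2R,5E)-2-chloro-6-[(4R,5R)-5-[(1R)-1-hydroxybutyl]-2,2-dimethyl-1,3-dioxolan-4-yl]hex-5-enoic acid | CCC[C@@H](O)[C@H]1OC(C)(C)O[C@@H]1/C=C/CC[C@@H](Cl)C(=O)O
F6 | step 7 | (1R)-1-[(4R,5R)-2,2-dimethyl-5-[(1E)-prop-1-en-1-yl]-1,3-dioxolan-4-yl]butyl (2S)-2-(formyloxy)hex-5-enoate | CCC[C@@H](OC(=O)[C@@H](OC=O)CCC=C)[C@H]1OC(C)(C)O[C@@H]1/C=C/C
F7 | step 7 | (1R)-1-[(4R,5R)-2,2-dimethyl-5-[(1E)-prop-1-en-1-yl]-1,3-dioxolan-4-yl]butyl (2S)-2-hydroxyhex-5-enoate | CCC[C@@H](OC(=O)[C@@H](O)CCC=C)[C@H]1OC(C)(C)O[C@@H]1/C=C/C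
F8 | step 7 | (3S,6E,8R,9R,10R)-3-hydroxy-8,9-(isopropylidenedioxy)-10-propyl-3,4,5,8,9,10-hexahydro-2H-oxecin-2-one | CCC[C@H]1OC(=O)[C@@H](O)CC/C=C/[C@H]2OC(C)(C)O[C@H]12
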